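The seven-membered carbocycle is closed last, through the bond between the spiro carbon and the adjacent aromatic carbon of the trimethoxybenzene ring. The 2,6-dimethoxycyclohexa-2,5-dienone ring is a dearomatised 4-alkyl-2,6-dimethoxyphenol, so both carbons to be joined are arene carbons of like, nucleophilic polarity. Two-electron oxidation of the phenol with a trivalent iodine reagent reverses the polarity of its para carbon; the trimethoxyphenyl ring attacks it, and one operation forms the ring, the quaternary spiro centre and the dienone. The precursor is an open-chain (1R,2S,3R)-1,4-diaryl-2,3-dimethylbutyl benzoate, built by an Evans syn-aldol and a hydroxyl-directed hydrogenation.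

Key step: step 11

Remark on the chemistry: the spiro carbon carries two identical ring arms and is not stereogenic, so three stereocentres are to be set; they are (7R,8S,9R) in spiro numbering and correspond to C3, C2 and C1 of the open-chain butyl benzoate. TiCl4 in step 7 is treated as a promoter outside the balance.

Step 1
Reactants: 1 3,4,5-trimethoxybenzaldehyde; 2 (R)-4-benzyl-3-propanoyl-1,3-oxazolidin-2-one
Product: 5 (4R)-4-benzyl-3-[(2R,3R)-3-hydroxy-2-methyl-3-(3,4,5-trimethoxyphenyl)propanoyl]-1,3-oxazolidin-2-one, via Z-dibutylboron enolate 3 (not isolated), via dibutylboron aldolate 4 (not isolated)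
Conditions: Bu2BOTf, iPr2NEt, CH2Cl2, 0 °C; then 1, −78 → 0 °C; then pH 7 buffer, MeOH, H2O2, 0 °C
Reagents that add atoms: none
Why: Evans syn-aldol reaction, in which the Z-boron enolate 3 reacts through a closed chair (Zimmerman–Traxler) transition state on the enolate face away from the benzyl group of the (R)-auxiliary, which should set C2 and C3 of the propanoyl chain as R,R (syn).

Step 2
Reactants: 5 the aldol adduct
Product: 6 (2R,3R)-3-hydroxy-N-methoxy-N,2-dimethyl-3-(3,4,5-trimethoxyphenyl)propanamide
Conditions: MeNHOMe·HCl, AlMe3, CH2Cl2, −20 → 0 °C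
Reagents that add atoms: N,O-dimethylhydroxylamine hydrochloride, CNOC.Cl
Why: Aluminium amide transamination (Weinreb amide formation), in which the free β-hydroxyl binds aluminium and steers acyl transfer to the exocyclic carbonyl, so the auxiliary should be released without retro-aldol cleavage or epimerisation.

Step 3
Reactants: 7 syringaldehyde (4-hydroxy-3,5-dimethoxybenzaldehyde)
Product: 8 4-(tert-butyldimethylsilyloxy)-3,5-dimethoxybenzaldehyde
Conditions: TBSCl, imidazole, DMF, 23 °C
Reagents that add atoms: tert-butyldimethylsilyl chloride, CC(C)(C)[Si](C)(C)Cl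
Why: Imidazole-promoted silylation of the phenol masks the acidic OH for the later organomagnesium step; no stereocentre is involved.

Step 4
Reactants: 8 the silyl-protected aldehyde
Product: 9 [4-(tert-butyldimethylsilyloxy)-3,5-dimethoxyphenyl]methanol
Conditions: NaBH4, MeOH, 0 °C
Reagents that add atoms: none
Why: Hydride reduction of the aryl aldehyde with NaBH4 is chemoselective and should leave the hindered aryl silyl ether intact.

Step 5
Reactants: 9 the benzylic alcohol
Product: 11 tert-butyl[4-(chloromethyl)-2,6-dimethoxyphenoxy]dimethylsilane, via benzylic chlorosulfite 10 (not isolated)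
Conditions: SOCl2, pyridine, CH2Cl2, 0 °C
Reagents that add atoms: thionyl chloride, O=S(Cl)Cl
Why: Chlorodehydroxylation through chlorosulfite 10 is facile for an electron-rich benzylic alcohol, and pyridine scavenges HCl so that the silyl ether survives.

Step 6
Reactants: 11 the benzylic chloride; 6 the Weinreb amide
Product: 14 (3R,4R)-1-[4-(tert-butyldimethylsilyloxy)-3,5-dimethoxyphenyl]-4-hydroxy-3-methyl-4-(3,4,5-trimethoxyphenyl)butan-2-one, via benzylmagnesium chloride 12 (not isolated), via tetrahedral magnesium adduct 13 (not isolated)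
Conditions: 11, Mg, THF, 0 °C (gives 12); 6, iPrMgCl (1 equiv), THF, −20 °C; then 12 (2 equiv), −20 → 0 °C; NH4Cl (aq)
Reagents that add atoms: none
Why: Weinreb ketone synthesis, in which the hydroxyl of 6 is first turned into its magnesium alkoxide and the benzylic Grignard reagent 12 then adds once to give the chelated adduct 13, which collapses to the ketone only on work-up, so over-addition and epimerisation of the α-stereocentre should be avoided.

Step 7
Reactants: 14 the β-hydroxy ketone
Product: 15 (1R,2S)-3-{[4-(tert-butyldimethylsilyloxy)-3,5-dimethoxyphenyl]methyl}-2-methyl-1-(3,4,5-trimethoxyphenyl)but-3-en-1-ol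
Conditions: Zn, CH2Br2, TiCl4, THF (reagent preformed at 0–5 °C); then 14, CH2Cl2, 0 → 23 °C
Reagents that add atoms: dibromomethane, BrCBr
Why: Takai–Lombardo methylenation, whose non-basic gem-dimetallic reagent methylenates readily enolisable ketones without retro-aldol cleavage or epimerisation next to the carbonyl and tolerates the free hydroxyl.

Step 8
Reactants: 15 the homoallylic alcohol
Product: 16 (1R,2S,3R)-4-[4-(tert-butyldimethylsilyloxy)-3,5-dimethoxyphenyl]-2,3-dimethyl-1-(3,4,5-trimethoxyphenyl)butan-1-ol
Conditions: [Rh(nbd)(dppb)]BF4 (5 mol %), H2 (60 bar), CH2Cl2, 23 °C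
Reagents that add atoms: none
Why: Hydroxyl-directed homogeneous hydrogenation with a cationic rhodium bisphosphine catalyst, in which the metal binds the homoallylic OH and the alkene and, in the chelate that keeps the allylic C–H next to the arylmethyl branch (least A(1,2) strain), delivers hydrogen to the face that makes C3 R (2,3-syn methyl groups); the purely steric preference (allylic hydrogen eclipsing the alkene, addition anti to the carbinol-bearing substituent) points to the same face, and high pressure should outrun alkene migration.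

Step 9
Reactants: 16 the saturated alcohol
Product: 17 (1R,2S,3R)-4-[4-(tert-butyldimethylsilyloxy)-3,5-dimethoxyphenyl]-2,3-dimethyl-1-(3,4,5-trimethoxyphenyl)butyl benzoate
Conditions: BzCl, pyridine, DMAP (cat.), CH2Cl2, 0 → 23 °C
Reagents that add atoms: benzoyl chloride, O=C(Cl)c1ccccc1
Why: DMAP-catalysed acylation of the secondary benzylic alcohol takes place at oxygen, so C1 keeps its configuration.

Step 10
Reactants: 17 the silyl-protected benzoate
Product: 18 (1R,2S,3R)-4-(4-hydroxy-3,5-dimethoxyphenyl)-2,3-dimethyl-1-(3,4,5-trimethoxyphenyl)butyl benzoate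
Conditions: Bu4NF, AcOH, THF, 0 °C
Reagents that add atoms: none
Why: Fluoride-mediated cleavage of the aryl silyl ether is much faster than attack on the benzoate, and acetic acid buffering keeps the phenoxide from promoting acyl transfer.

Step 11
Reactants: 18 the phenolic benzoate
Product: 20 (7R,8S,9R)-2,3,3',4,5'-pentamethoxy-7,8-dimethyl-4'-oxo-6,7,8,9-tetrahydrospiro[benzo[7]annulene-5,1'-cyclohexa[2,5]diene]-9-yl benzoate (CNP0201356.1), via aryloxy-λ3-iodane 19 (not isolated)
Conditions: PhI(OCOCF3)2 (1.1 equiv), CF3CH2OH, −40 °C; then NaHCO3 (aq), −40 → 0 °C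
Reagents that add atoms: none
Why: Ligand exchange at trivalent iodine gives aryloxyiodane 19, whose loss of iodobenzene and trifluoroacetate turns the phenol ring into a phenoxonium ion that is electrophilic at the carbon para to oxygen; the trimethoxyphenyl ring attacks this carbon through C2 (ortho to the benzylic carbon, ortho and para to methoxy groups) and rearomatises by proton loss, so two nucleophilic arene carbons are joined by polarity reversal. The closest known reaction type is the hypervalent iodine mediated intramolecular oxidative para coupling of a phenol to a tethered electron-rich arene (dearomative ipso-spirocyclisation of 1,4-diarylbutanes to spirodienones). The seven-membered ring closes by attack on the para carbon of the phenoxonium ion, exo with respect to the dienone π system (7-exo-trig at the electrophile), and the four-carbon tether cannot deliver the arene to any other position. No new stereocentre should result, because the dienone ring is symmetric about the spiro carbon, and the three existing centres are not epimerisable under these conditions. The step needs C–C over C–O bond formation and survival of the dienone: the two methoxy groups block the ortho positions of the phenol, C2 and C6 of the trimethoxyphenyl ring are equivalent, the benzoate removes the only internal oxygen nucleophile, the fluoroalcohol is non-nucleophilic, and low temperature with a cold bicarbonate quench should limit the acid-induced dienone–phenol rearrangement.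

Compound list
1 | 3,4,5-trimethoxybenzaldehyde | COc1cc(C=O)cc(OC)c1OC | starting material
2 | (R)-4-benzyl-3-propanoyl-1,3-oxazolidin-2-one | CCC(=O)N1[C@H](Cc2ccccc2)COC1=O | starting material
3 | Z-dibutylboron enolate of 2 | C/C=C(\OB(CCCC)CCCC)N1[C@H](Cc2ccccc2)COC1=O | intermediate
4 | dibutylboron aldolate of 5 | COc1cc(cc(OC)c1OC)[C@H](OB(CCCC)CCCC)[C@@H](C)C(=O)N1[C@H](Cc2ccccc2)COC1=O | intermediate
5 | (4R)-4-benzyl-3-[(2R,3R)-3-hydroxy-2-methyl-3-(3,4,5-trimethoxyphenyl)propanoyl]-1,3-oxazolidin-2-one | COc1cc(cc(OC)c1OC)[C@H](O)[C@@H](C)C(=O)N1[C@H](Cc2ccccc2)COC1=O | intermediate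
6 | (2R,3R)-3-hydroxy-N-methoxy-N,2-dimethyl-3-(3,4,5-trimethoxyphenyl)propanamide | COc1cc(cc(OC)c1OC)[C@H](O)[C@@H](C)C(=O)N(C)OC | intermediate
7 | syringaldehyde (4-hydroxy-3,5-dimethoxybenzaldehyde) | COc1cc(C=O)cc(OC)c1O | starting material
8 | 4-(tert-butyldimethylsilyloxy)-3,5-dimethoxybenzaldehyde | COc1cc(C=O)cc(OC)c1O[Si](C)(C)C(C)(C)C | intermediate
9 | [4-(tert-butyldimethylsilyloxy)-3,5-dimethoxyphenyl]methanol | COc1cc(CO)cc(OC)c1O[Si](C)(C)C(C)(C)C | intermediate
10 | chlorosulfite of 9 | COc1cc(COS(Cl)=O)cc(OC)c1O[Si](C)(C)C(C)(C)C | intermediate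
11 | tert-butyl[4-(chloromethyl)-2,6-dimethoxyphenoxy]dimethylsilane | COc1cc(CCl)cc(OC)c1O[Si](C)(C)C(C)(C)C | intermediate
12 | [4-(tert-butyldimethylsilyloxy)-3,5-dimethoxybenzyl]magnesium chloride | COc1cc(C[Mg]Cl)cc(OC)c1O[Si](C)(C)C(C)(C)C | intermediate
13 | tetrahedral magnesium adduct of 12 and the alkoxide of 6 (hemiaminal carbon unassigned) | COc1cc(cc(OC)c1OC)[C@H](O[Mg]Cl)[C@@H](C)C(O[Mg]Cl)(N(C)OC)Cc1cc(OC)c(O[Si](C)(C)C(C)(C)C)c(OC)c1 | intermediate
14 | (3R,4R)-1-[4-(tert-butyldimethylsilyloxy)-3,5-dimethoxyphenyl]-4-hydroxy-3-methyl-4-(3,4,5-trimethoxyphenyl)butan-2-one | COc1cc(cc(OC)c1OC)[C@H](O)[C@@H](C)C(=O)Cc1cc(OC)c(O[Si](C)(C)C(C)(C)C)c(OC)c1 | intermediate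
15 | (1R,2S)-3-{[4-(tert-butyldimethylsilyloxy)-3,5-dimethoxyphenyl]methyl}-2-methyl-1-(3,4,5-trimethoxyphenyl)but-3-en-1-ol | COc1cc(cc(OC)c1OC)[C@H](O)[C@@H](C)C(=C)Cc1cc(OC)c(O[Si](C)(C)C(C)(C)C)c(OC)c1 | intermediate
16 | (1R,2S,3R)-4-[4-(tert-butyldimethylsilyloxy)-3,5-dimethoxyphenyl]-2,3-dimethyl-1-(3,4,5-trimethoxyphenyl)butan-1-ol | COc1cc(cc(OC)c1OC)[C@H](O)[C@@H](C)[C@H](C)Cc1cc(OC)c(O[Si](C)(C)C(C)(C)C)c(OC)c1 | intermediate
17 | (1R,2S,3R)-4-[4-(tert-butyldimethylsilyloxy)-3,5-dimethoxyphenyl]-2,3-dimethyl-1-(3,4,5-trimethoxyphenyl)butyl benzoate | COc1cc(cc(OC)c1OC)[C@H](OC(=O)c1ccccc1)[C@@H](C)[C@H](C)Cc1cc(OC)c(O[Si](C)(C)C(C)(C)C)c(OC)c1 | intermediate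
18 | (1R,2S,3R)-4-(4-hydroxy-3,5-dimethoxyphenyl)-2,3-dimethyl-1-(3,4,5-trimethoxyphenyl)butyl benzoate | COc1cc(cc(OC)c1OC)[C@H](OC(=O)c1ccccc1)[C@@H](C)[C@H](C)Cc1cc(OC)c(O)c(OC)c1 | intermediate
19 | aryloxy(phenyl)-λ3-iodanyl trifluoroacetate of 18 | COc1cc(cc(OC)c1OC)[C@H](OC(=O)c1ccccc1)[C@@H](C)[C@H](C)Cc1cc(OC)c(OI(OC(=O)C(F)(F)F)c2ccccc2)c(OC)c1 | intermediate
20 | (7R,8S,9R)-2,3,3',4,5'-pentamethoxy-7,8-dimethyl-4'-oxo-6,7,8,9-tetrahydrospiro[benzo[7]annulene-5,1'-cyclohexa[2,5]diene]-9-yl benzoate (CNP0201356.1) | COC1=CC2(C=C(OC)C1=O)C[C@@H](C)[C@H](C)[C@@H](OC(=O)c1ccccc1)c1cc(OC)c(OC)c(OC)c12 | target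

Total step count: 11.
Longest linear sequence: 9 steps (from 7 through steps 3 to 11).

Steps most likely to fail

Step 8. Hydrogen may be delivered to both alkene faces if the unbound pathway competes with the hydroxyl-bound one, or the 1,1-disubstituted alkene may migrate into conjugation with the aryl ring before reduction; either process erodes the configuration at C3. The fallback sets out from 15 and replaces hydrogenation by hydroboration and deoxygenation. Silylation of 15 (Et3SiCl, imidazole) should give triethylsilyl ether F1. 9-BBN in THF should place boron on the terminal carbon and hydrogen on C3 with the usual 1,2-induction (allylic hydrogen eclipsing the alkene, attack anti to the larger allylic substituent), which is the face wanted, to give B-alkyl-9-borabicyclononane F2. Oxidation with NaBO3·4H2O should give primary alcohol F3. TsCl and pyridine should give tosylate F4, and LiEt3BH should reduce it to the methyl compound, triethylsilyl ether F5. PPTS in MeOH removes the triethylsilyl group only, and the fallback comes back to the route at 16.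

Step 11. The spirodienone may undergo the dienone–phenol shift to a dibenzocyclooctadiene under the acid set free, or the phenoxonium ion may be intercepted by the solvent before the ring closes. The fallback sets out from 18 and separates oxidation from C–C bond formation. PhI(OAc)2 in MeOH at 0 °C should give the 4-methoxycyclohexa-2,5-dienone (quinol methyl ether) F6. BF3·OEt2 in CH2Cl2 at −78 °C should then ionise the tertiary methoxy group, and the same cation is captured by the trimethoxyphenyl ring under aprotic conditions; the fallback comes back to the route at 20.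

Step 7. Retro-aldol cleavage or enolisation of the β-hydroxy benzyl ketone, with loss of configuration next to the carbonyl, may compete with methylenation. The fallback sets out from 14 and uses a two-stage Peterson olefination. Me3SiCH2Li with CeCl3 in THF at −78 °C (a non-basic organocerium addition) should give β-hydroxysilane F7. KH in THF at 0 °C should then effect syn-elimination, and the fallback comes back to the route at 15.

Further compounds
F1 | step 8 | triethylsilyl ether of 15 | COc1cc(cc(OC)c1OC)[C@H](O[Si](CC)(CC)CC)[C@@H](C)C(=C)Cc1cc(OC)c(O[Si](C)(C)C(C)(C)C)c(OC)c1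
F2 | step 8 | B-alkyl-9-borabicyclo[3.3.1]nonane from F1 | COc1cc(cc(OC)c1OC)[C@H](O[Si](CC)(CC)CC)[C@@H](C)[C@H](CB2C3CCCC2CCC3)Cc1cc(OC)c(O[Si](C)(C)C(C)(C)C)c(OC)c1
F3 | step 8 | (2R,3S,4R)-2-{[4-(tert-butyldimethylsilyloxy)-3,5-dimethoxyphenyl]methyl}-3-methyl-4-(triethylsilyloxy)-4-(3,4,5-trimethoxyphenyl)butan-1-ol | COc1cc(cc(OC)c1OC)[C@H](O[Si](CC)(CC)CC)[C@@H](C)[C@H](CO)Cc1cc(OC)c(O[Si](C)(C)C(C)(C)C)c(OC)c1
F4 | step 8 | 4-methylbenzenesulfonate of F3 | COc1cc(cc(OC)c1OC)[C@H](O[Si](CC)(CC)CC)[C@@H](C)[C@H](COS(=O)(=O)c2ccc(C)cc2)Cc1cc(OC)c(O[Si](C)(C)C(C)(C)C)c(OC)c1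
F5 | step 8 | triethylsilyl ether of 16 | COc1cc(cc(OC)c1OC)[C@H](O[Si](CC)(CC)CC)[C@@H](C)[C@H](C)Cc1cc(OC)c(O[Si](C)(C)C(C)(C)C)c(OC)c1
F6 | step 11 | (1R,2S,3R)-2,3-dimethyl-4-(1,3,5-trimethoxy-4-oxocyclohexa-2,5-dien-1-yl)-1-(3,4,5-trimethoxyphenyl)butyl benzoate | COC1=CC(OC)(C[C@@H](C)[C@H](C)[C@@H](OC(=O)c2ccccc2)c2cc(OC)c(OC)c(OC)c2)C=C(OC)C1=O
F7 | step 7 | β-hydroxysilane from 14 (tertiary carbinol centre unassigned) | COc1cc(cc(OC)c1OC)[C@H](O)[C@@H](C)C(O)(C[Si](C)(C)C)Cc1cc(OC)c(O[Si](C)(C)C(C)(C)C)c(OC)c1
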